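The ratio to carry through this problem compares two fates of X.E: capture by free E against the turn into J. You feed X steadily into E in a row of flasks and ask how much J stands at the end.

common to all: X 35 mM (fed, over 8.0 h); time 12 h

| run | E |
|---|---|
| dawn | 0.250 equiv |
| summer | 0.500 equiv |
| autumn | 1.00 equiv |
| midnight | 2.00 equiv |
| spring | 4.00 equiv |

    X + J → X.J (k1 = 0.619 M⁻¹ min⁻¹)
    X + E → X.E (k2 = 0.293 M⁻¹ min⁻¹)
    E + X.E ⇌ E.X.E (K3 = 593 M⁻¹, k3 = 0.395 M⁻¹ min⁻¹)
    X.E → J (k4 = 0.0128 min⁻¹)

- in percentages every species weighs as the X in it: one X.J counts as two
- "hardly changes" means that all values lie within two and a half points (for a concentration: within two and a half percent of the largest)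
- run time (dawn): 12 h

- amount of J at the end, in percent of the X charged for dawn, summer, autumn, midnight, spring, in this order
- the course of these numbers from the first flask to the last (falls, then rises / falls all the way / hardly changes / rises all the way / rises, then falls)

Put a number on the ratio for spring, the last flask of the row. At the charge of spring, the capture constant times c(E), over the constant of the turn into J, gives 4.32; this forward rate of capture of X.E over its rate to J, at a stated c(E), is the trap ratio, a selectivity factor. So in spring a share 18.8 % of X.E goes straight to J at that c(E).

For a bound from above, note that one X holds two E at most, so in spring c(E) stays above 70.0 mM. For spring that gives a ratio of 2.16 and a share of 31.6 %. E.X.E also comes back, with a half-life of 17.3 h by the way back alone, longer than the run. Letting the trapped part return for the whole run, as if it had stood from the start, puts my ceiling for J in spring at about 39.9 %.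

For a rough bound from below, take the charged share with no return, then charge the attack of X on J. Taking c(E) near 105 mM in spring, the share is 23.6 %, and I take c(J) as 4.13 mM on average, so I reckon X diverted at 8.30 % of its rate to X.E. Each diverted X also costs one J, which leaves about 8.93 %.

To tighten, use the middle share, the same attack, and a return over the mean stay of 8.00 h. I commit to 18.3 % for spring. This reckoning gives no figure for midnight.

The forecast gives 1 %, 3 %, 14.5 %, 20.5 % and 22.5 %, a course that rises all the way, and adds: “The last two are close, so the shape there is less certain”. Its spring value lies inside my bracket but higher than my own figure.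

The flasks give 1.22 %, 4.54 %, 14.5 %, 24.0 % and 20.9 %: the row rises, then falls, with the turn read near 2.3 equiv at 24.4 %. In spring at 12.0 h, free E stands at 60 % of its charge, so the trap ratio is 2.59, and E.X.E holds 66.4 % against 20.9 % for J. In dawn the charged ratio 0.270, scaled by the 3.5 % of E left, falls to 0.00945, and the forward rates at 12.0 h read 110 in favour of J, with E.X.E at 1.54 %.

The numbers of this flask are invented, and the outcome is calculated.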